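**Retrosynthetic overview**

- The strategy rests on the C3–C4 bond of the pyrrole ring. It joins the nonadecyl-bearing C3 to the unsubstituted C4–H, so it can serve as the ring olefin of a 2,5-dihydro-1H-pyrrole (N1, sp3 C2 carrying the ester, sp3 C5) that lies two hydrogens below the aromatic ring. The endgame is therefore Boc removal and dehydrogenation of that 3-pyrroline.
- The only ring is closed at C3=C4 by ring-closing metathesis of methyl N-allyl-N-Boc-α-(1-nonadecylvinyl)glycinate; the allyl CH becomes C4 and the substituted vinyl carbon becomes C3.
- The diene is cut at C2–C3 and C2–N: a Petasis three-component union of henicos-1-en-2-ylboronic acid, glyoxylic acid and allylamine, followed by N-Boc protection and O-methylation.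
- The boronic acid comes from 2-bromohenicos-1-ene (Mg, then B(OiPr)3), itself made by CuI-catalysed coupling of octadecylmagnesium bromide with 2,3-dibromopropene.

Key step: step 6

Assumption: the target has no stereocentre, so the sp3 C2 centre of compounds 11 to 15 is carried as the racemate and vanishes on aromatisation; glyoxylic acid is used as its monohydrate, and salt forms that differ from a numbered compound only by a proton are not numbered separately.

**Route**

Step 1
Reactants: 1 1-bromooctadecane; 2 2,3-dibromopropene
Product: 4 2-bromohenicos-1-ene, via octadecylmagnesium bromide 3 (not isolated)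
Conditions: 1, Mg, THF, 50 °C; then added to 2 (1.3 equiv), CuI (5 mol%), THF, −10 °C to rt
Reagents that add atoms: none
Why: CuI-catalysed allylic substitution of the allylic bromide by the primary alkyl Grignard reagent (SN2 and SN2' attack converge on the same product), while the vinylic C–Br bond is inert under these conditions.

Step 2
Reactants: 4 2-bromohenicos-1-ene
Product: 7 henicos-1-en-2-ylboronic acid, via henicos-1-en-2-ylmagnesium bromide 5 (not isolated), via diisopropyl henicos-1-en-2-ylboronate 6 (not isolated)
Conditions: Mg (I2 cat.), THF, 55 °C; added to B(OiPr)3 (1.5 equiv), THF, −40 °C to rt; 1 M HCl, 0 °C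
Reagents that add atoms: triisopropyl borate CC(C)OB(OC(C)C)OC(C)C; water O
Why: Insertion of Mg into the vinylic C–Br bond, borylation of the alkenyl Grignard reagent with a trialkyl borate (low temperature and excess borate suppress double addition) and acid hydrolysis of the boronate ester, the standard boronic acid synthesis.

Step 3
Reactants: 7 henicos-1-en-2-ylboronic acid; 8 glyoxylic acid; 9 allylamine
Product: 11 2-(allylamino)-3-methylidenedocosanoic acid (racemic), via 2-(allylimino)acetic acid 10 (not isolated)
Conditions: 8 monohydrate (1.0 equiv), 9 (1.0 equiv), 7 (1.2 equiv), CH2Cl2–HFIP (9:1), rt, 24–48 h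
Reagents that add atoms: none
Why: Petasis borono-Mannich reaction, in which the carboxylate of the iminium species binds boron and the resulting tetracoordinate boronate transfers the alkenyl group through its boron-bearing carbon to the iminium carbon, so the 1-nonadecylvinyl unit arrives intact; the C2 stereocentre forms without control (racemic), which is immaterial because it becomes sp2 in the target.

Step 4
Reactants: 11 2-(allylamino)-3-methylidenedocosanoic acid
Product: 12 2-[allyl(tert-butoxycarbonyl)amino]-3-methylidenedocosanoic acid (racemic)
Conditions: Boc2O (1.5 equiv), Et3N (2 equiv), MeOH, 40 °C; then 10% aq. citric acid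
Reagents that add atoms: di-tert-butyl dicarbonate CC(C)(C)OC(=O)OC(=O)OC(C)(C)C
Why: Carbamate formation on the secondary amine; at the carboxylate stage the α-C–H is not acidic, so the amine base should not move the β,γ-double bond into conjugation.

Step 5
Reactants: 12 2-[allyl(tert-butoxycarbonyl)amino]-3-methylidenedocosanoic acid
Product: 13 methyl 2-[allyl(tert-butoxycarbonyl)amino]-3-methylidenedocosanoate (racemic)
Conditions: MeI (1.5 equiv), KHCO3 (2 equiv), DMF, rt
Reagents that add atoms: iodomethane CI
Why: SN2 O-alkylation of the carboxylate; hydrogencarbonate is too weak a base to deprotonate the α-C–H of the ester, so the 1,1-disubstituted olefin should stay in place.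

Step 6
Reactants: 13 methyl 2-[allyl(tert-butoxycarbonyl)amino]-3-methylidenedocosanoate
Product: 14 1-tert-butyl 2-methyl 3-nonadecyl-2,5-dihydro-1H-pyrrole-1,2-dicarboxylate (racemic)
Conditions: second-generation Grubbs catalyst (H2IMes)(PCy3)Cl2Ru=CHPh (5 mol%), 1,4-benzoquinone (10 mol%), CH2Cl2 (0.01 M), 40 °C, Ar
Reagents that add atoms: none
Why: Olefin ring-closing metathesis by the Chauvin mechanism: after PCy3 loss the 14-electron carbene (H2IMes)Cl2Ru=CHPh engages the unhindered monosubstituted N-allyl olefin, [2+2] cycloaddition and cycloreversion expel styrene and place the alkylidene on the allyl terminus, and this carbene adds intramolecularly across the 1,1-disubstituted olefin to a ruthenacyclobutane whose cycloreversion gives the C3=C4 bond and (H2IMes)Cl2Ru=CH2, which re-enters the cycle with loss of ethylene. The closest known reaction type is the ring-closing metathesis of N-acyl N-allyl allylic amines, such as N-allyl vinylglycine carbamates, to 3-pyrrolines with N-heterocyclic-carbene ruthenium catalysts, including closures that give trisubstituted ring olefins. The single ring, the five-membered 2,5-dihydropyrrole, is closed by forming its endocyclic double bond between the former allyl CH (C4) and the nonadecyl-bearing vinyl carbon (C3), with N1, C2 and C5 already joined in the chain. No stereocentre is created: the ring olefin can only be cis, and the existing racemic C2 centre is untouched. The step needs ring closure to outrun intermolecular metathesis and double-bond migration; the 1,1-disubstituted olefin does not homodimerise, five-membered closure is kinetically favoured at 0.01 M, the non-basic carbamate nitrogen cannot bind the metal, and benzoquinone intercepts Ru–H species. Regiochemistry is fixed because the chain already sits on the carbon that becomes C3, and loss of volatile ethylene drives the equilibrium.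

Step 7
Reactants: 14 1-tert-butyl 2-methyl 3-nonadecyl-2,5-dihydro-1H-pyrrole-1,2-dicarboxylate
Product: 15 methyl 3-nonadecyl-2,5-dihydro-1H-pyrrole-2-carboxylate (racemic)
Conditions: TFA–CH2Cl2 (1:4), 0 °C to rt; then sat. aq. NaHCO3
Reagents that add atoms: none
Why: Acidolysis of the tert-butyl carbamate with loss of 2-methylpropene and CO2; the methyl ester and the trisubstituted ring olefin should tolerate TFA at room temperature.

Step 8
Reactants: 15 methyl 3-nonadecyl-2,5-dihydro-1H-pyrrole-2-carboxylate
Product: 16 methyl 3-nonadecyl-1H-pyrrole-2-carboxylate (target)
Conditions: activated MnO2 (10 equiv), CH2Cl2, rt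
Reagents that add atoms: none
Why: Oxidative dehydrogenation of a 3-pyrroline to the pyrrole, driven by aromatisation; the two hydrogens removed are those of the doubly activated C2–H (allylic, α to nitrogen and to the ester) and of N1, which also removes the racemic centre.

**Compound list**

1 | 1-bromooctadecane | CCCCCCCCCCCCCCCCCCBr | starting material
2 | 2,3-dibromopropene | C=C(Br)CBr | starting material
3 | octadecylmagnesium bromide | CCCCCCCCCCCCCCCCCC[Mg]Br | intermediate
4 | 2-bromohenicos-1-ene | C=C(Br)CCCCCCCCCCCCCCCCCCC | intermediate
5 | henicos-1-en-2-ylmagnesium bromide | C=C([Mg]Br)CCCCCCCCCCCCCCCCCCC | intermediate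
6 | diisopropyl henicos-1-en-2-ylboronate | C=C(B(OC(C)C)OC(C)C)CCCCCCCCCCCCCCCCCCC | intermediate
7 | henicos-1-en-2-ylboronic acid | C=C(B(O)O)CCCCCCCCCCCCCCCCCCC | intermediate
8 | glyoxylic acid | O=CC(=O)O | starting material
9 | allylamine | C=CCN | starting material
10 | 2-(allylimino)acetic acid | C=CCN=CC(=O)O | intermediate
11 | 2-(allylamino)-3-methylidenedocosanoic acid (racemic) | C=CCNC(C(=O)O)C(=C)CCCCCCCCCCCCCCCCCCC | intermediate
12 | 2-[allyl(tert-butoxycarbonyl)amino]-3-methylidenedocosanoic acid (racemic) | C=CCN(C(=O)OC(C)(C)C)C(C(=O)O)C(=C)CCCCCCCCCCCCCCCCCCC | intermediate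
13 | methyl 2-[allyl(tert-butoxycarbonyl)amino]-3-methylidenedocosanoate (racemic) | C=CCN(C(=O)OC(C)(C)C)C(C(=O)OC)C(=C)CCCCCCCCCCCCCCCCCCC | intermediate
14 | 1-tert-butyl 2-methyl 3-nonadecyl-2,5-dihydro-1H-pyrrole-1,2-dicarboxylate (racemic) | CCCCCCCCCCCCCCCCCCCC1=CCN(C(=O)OC(C)(C)C)C1C(=O)OC | intermediate
15 | methyl 3-nonadecyl-2,5-dihydro-1H-pyrrole-2-carboxylate (racemic) | CCCCCCCCCCCCCCCCCCCC1=CCNC1C(=O)OC | intermediate
16 | methyl 3-nonadecyl-1H-pyrrole-2-carboxylate | CCCCCCCCCCCCCCCCCCCc1cc[nH]c1C(=O)OC | target

**Step count**

Total: 8 steps. Longest linear sequence: 8 steps (1 to 16).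

**Steps most likely to fail**

Step 3 (Petasis reaction). Alkenyl transfer from the α-branched boronate to the iminium carbon may be slow, so that protodeboronation of 7 and a second borono-Mannich alkylation of the product amine compete. The fallback sets out from 4 and returns to the route at 13, replacing the three-component C–C bond formation by a 1,2-addition to an aldehyde followed by C–N bond formation. Grignard reagent 5, made from 4 as in step 2, would be added to methyl glyoxylate in THF at −78 °C to give methyl 2-hydroxy-3-methylidenedocosanoate F1 (racemic). Tf2O and 2,6-lutidine in CH2Cl2 at −78 °C would convert it into methyl 3-methylidene-2-(trifluoromethylsulfonyloxy)docosanoate F2. Without isolation, allylamine (−78 to 0 °C) should displace the triflate at the carbon α to the ester in an SN2 reaction and give methyl 2-(allylamino)-3-methylidenedocosanoate F3. Boc2O in THF at 40 °C without added base would then give 13.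

Step 6 (ring-closing metathesis). The alkylidene formed on the allyl group may be held by the carbamate carbonyl and close only slowly onto the hindered 1,1-disubstituted olefin, so that catalyst decay and Ru–H-induced migration of the allyl double bond to the enamide overtake ring closure. The fallback sets out from 13 and returns to the route at 16; it moves the closure to a sulfonamide, which has no chelating N-acyl carbonyl, and turns the aromatisation into a redox-neutral elimination. TFA in CH2Cl2 would remove the Boc group of 13 to give methyl 2-(allylamino)-3-methylidenedocosanoate F3, the amino ester already named above. TsCl, pyridine and DMAP (cat.) in CH2Cl2 would give methyl 2-[allyl(4-methylphenylsulfonyl)amino]-3-methylidenedocosanoate F4. Ring-closing metathesis with the same second-generation Grubbs catalyst in toluene at 80 °C should give methyl 1-(4-methylphenylsulfonyl)-3-nonadecyl-2,5-dihydro-1H-pyrrole-2-carboxylate F5. DBU in DMF would then remove the C2 proton, expel 4-methylbenzenesulfinate from N1 and, after tautomerisation, give 16 without an oxidant.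

Step 2 (alkenyl Grignard formation and borylation). Insertion of Mg into the vinylic bromide of the waxy long-chain substrate may be incomplete, with dehydrobromination by the Grignard reagent already formed and double addition to the borate as side processes. The fallback sets out from 4 and returns to the route at 7, replacing the organomagnesium route by a catalytic borylation. Miyaura borylation of 4 with bis(pinacolato)diboron, PdCl2(PPh3)2 (3 mol%), PPh3 (6 mol%) and KOPh in toluene at 50 °C should give 2-(henicos-1-en-2-yl)-4,4,5,5-tetramethyl-1,3,2-dioxaborolane F6. Oxidative cleavage of the pinacol unit with NaIO4 and NH4OAc in acetone–water at rt would then release 7.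

**Further compounds**

F1 | step 3 | methyl 2-hydroxy-3-methylidenedocosanoate (racemic) | C=C(CCCCCCCCCCCCCCCCCCC)C(O)C(=O)OC
F2 | step 3 | methyl 3-methylidene-2-(trifluoromethylsulfonyloxy)docosanoate (racemic) | C=C(CCCCCCCCCCCCCCCCCCC)C(OS(=O)(=O)C(F)(F)F)C(=O)OC
F3 | step 3 | methyl 2-(allylamino)-3-methylidenedocosanoate (racemic) | C=CCNC(C(=O)OC)C(=C)CCCCCCCCCCCCCCCCCCC
F4 | step 6 | methyl 2-[allyl(4-methylphenylsulfonyl)amino]-3-methylidenedocosanoate (racemic) | C=CCN(S(=O)(=O)c1ccc(C)cc1)C(C(=O)OC)C(=C)CCCCCCCCCCCCCCCCCCC
F5 | step 6 | methyl 1-(4-methylphenylsulfonyl)-3-nonadecyl-2,5-dihydro-1H-pyrrole-2-carboxylate (racemic) | CCCCCCCCCCCCCCCCCCCC1=CCN(S(=O)(=O)c2ccc(C)cc2)C1C(=O)OC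
F6 | step 2 | 2-(henicos-1-en-2-yl)-4,4,5,5-tetramethyl-1,3,2-dioxaborolane | C=C(CCCCCCCCCCCCCCCCCCC)B1OC(C)(C)C(C)(C)O1
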